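**Retrosynthetic overview**
1. The target is an 8,9-seco-ent-kaurane: a ring D cyclopentenone (C8, C14, C13, C16, C15) bridges a ten-membered ring (C5–C10, C9, C11–C14, C8), which is trans-fused to ring A (C1–C5, C10).
2. Enabling feature: ring A holds the aldol retron C1(OH)–C10(quaternary)–C9(=O). The ten-membered ring holds the oxy-Cope retron C9(=O)–C10–C5–C6–C7=C8, once the C7 carbinol/C8=C14 enone is read as the ene product of a C7=C8–C15 enone. C8 and C9 are the two ends of the broken kaurane C8–C9 bond.
3. Key disconnection (one operation): C1–C10 (aldol, ring A) and C5–C6 with re-formation of C8–C9 (retro-oxy-Cope). This gives a 2-alkenyl-1-vinylbicyclo[3.2.1]octan-2-ol whose achiral side chain ends in a β-methoxy enal.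
4. The carbinol comes from C9–C10 alkenyl-metal addition of a hydroxypivalate-derived chain to a bicyclic ketone. That ketone is made from (+)-nopinone by cyclobutane C–C cleavage and deconjugative alkylation (C8–C15).
5. Ring order: ring D (step 5), ten-membered ring (step 15), ring A (step 15, last). End game: C3 reduction and acetylation, C15 allylic oxidation, singlet-oxygen ene reaction for C7–OH and C8=C14.

Key step: step 15

Remark: locants C1–C20 follow ent-kaurane numbering throughout; the target is read from the SMILES as 1S,3S,5R,7R,10S,13R.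

Step 1
Reactants: 1 (+)-nopinone
Product: 4 (E)-3-ethylidenenopinone, via lithium aldolate 2 (not isolated), via mesylate 3 (not isolated)
Conditions: LiN(i-Pr)2, THF, −78 °C; CH3CHO; then MsCl, Et3N, 0 °C; DBU, rt
Reagents that add atoms: acetaldehyde, CC=O
Why: The kinetic lithium enolate of 1 (enolisable only toward C3) adds to acetaldehyde in a directed aldol reaction and the derived mesylate undergoes E1cB elimination to the more stable (E)-enone, so no new stereocentre survives.

Step 2
Reactants: 4 (E)-3-ethylidenenopinone
Product: 5 (R,E)-4-(2-bromopropan-2-yl)-2-ethylidenecyclohexan-1-one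
Conditions: HBr (33% in AcOH), CH2Cl2, 0 °C
Reagents that add atoms: hydrogen bromide, Br
Why: Acid-mediated strain-release heterolysis of the cyclobutyl ketone (Grob-type C–C cleavage of the bond between the carbonyl α-carbon and the gem-dimethyl carbon) should give the enol and a tertiary cation that is captured by bromide, so the former C5 stereocentre of nopinone is kept as the only stereocentre (later C13).

Step 3
Reactants: 5 (R,E)-4-(2-bromopropan-2-yl)-2-ethylidenecyclohexan-1-one
Product: 6 (R,E)-2-ethylidene-4-(prop-1-en-2-yl)cyclohexan-1-one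
Conditions: KOt-Bu, t-BuOH/THF, 0 °C to rt
Reagents that add atoms: none
Why: E2 dehydrobromination with a bulky alkoxide should remove one of the six methyl hydrogens in preference to the single ring methine hydrogen, giving the isopropenyl group without touching the stereocentre.

Step 4
Reactants: 6 (R,E)-2-ethylidene-4-(prop-1-en-2-yl)cyclohexan-1-one
Product: 7 (R,E)-4-(3-chloroprop-1-en-2-yl)-2-ethylidenecyclohexan-1-one
Conditions: Ca(OCl)2, CO2 (solid), CH2Cl2/H2O, 0 °C
Reagents that add atoms: calcium hypochlorite, [Ca+2].[O-]Cl.[O-]Cl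
Why: Ene-type allylic chlorination by HOCl should attack only the electron-rich 1,1-disubstituted alkene with shift of the double bond, leaving the electron-poor enone untouched.

Step 5
Reactants: 7 (R,E)-4-(3-chloroprop-1-en-2-yl)-2-ethylidenecyclohexan-1-one
Product: 9 (1S,5R)-1-ethenyl-6-methylidenebicyclo[3.2.1]octan-2-one, via potassium dienolate 8 (not isolated)
Conditions: KOt-Bu, t-BuOH/THF, rt
Reagents that add atoms: none
Why: Deconjugative intramolecular α-alkylation: the extended dienolate formed under equilibrating conditions should be alkylated at its α-carbon (C8) by the tethered allylic chloride in a 5-exo-tet closure of ring D, and the C13 stereocentre forces both bridges to the same face, which fixes the new quaternary centre.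

Step 6
Reactants: 10 methyl 3-hydroxy-2,2-dimethylpropanoate
Product: 11 methyl 2,2-dimethyl-3-oxopropanoate
Conditions: TEMPO (cat.), PhI(OAc)2, CH2Cl2, rt
Reagents that add atoms: none
Why: TEMPO-catalysed oxidation of the primary neopentyl alcohol should stop cleanly at the non-enolisable aldehyde.

Step 7
Reactants: 11 methyl 2,2-dimethyl-3-oxopropanoate
Product: 12 methyl 2,2-dimethylbut-3-ynoate
Conditions: dimethyl (1-diazo-2-oxopropyl)phosphonate, K2CO3, MeOH, 0 °C to rt
Reagents that add atoms: dimethyl (1-diazo-2-oxopropyl)phosphonate, CC(=O)C(=[N+]=[N-])P(=O)(OC)OC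
Why: Ohira–Bestmann (Seyferth–Gilbert) homologation should convert the non-enolisable aldehyde into the terminal alkyne in methanol, which leaves the methyl ester unchanged.

Step 8
Reactants: 12 methyl 2,2-dimethylbut-3-ynoate
Product: 14 methyl 2,2-dimethylpent-3-ynoate, via lithium acetylide 13 (not isolated)
Conditions: LiN(SiMe3)2, THF, −78 °C; MeI, −78 °C to rt
Reagents that add atoms: iodomethane, CI
Why: Deprotonation of the terminal alkyne (the ester has no α-hydrogen) followed by SN2 methylation of the acetylide should give the internal alkyne.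

Step 9
Reactants: 14 methyl 2,2-dimethylpent-3-ynoate
Product: 16 methyl (E)-4-iodo-2,2-dimethylpent-3-enoate, via alkenylzirconocene chloride 15 (not isolated)
Conditions: Cp2Zr(H)Cl, THF, rt; then I2, 0 °C
Reagents that add atoms: diiodine, II
Why: syn-Hydrozirconation should place zirconium on the alkyne carbon remote from the quaternary centre, and iodinolysis with retention then gives the (E)-alkenyl iodide with iodine trans to the quaternary carbon.

Step 10
Reactants: 16 methyl (E)-4-iodo-2,2-dimethylpent-3-enoate
Product: 17 methyl (E)-6-iodo-4,4-dimethyl-3-oxohept-5-enoate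
Conditions: methyl acetate, LiN(i-Pr)2, THF, −78 °C; then 16, −78 to 0 °C
Reagents that add atoms: methyl acetate, CC(=O)OC
Why: Crossed Claisen condensation of the non-enolisable neopentyl ester with the lithium enolate of methyl acetate should be driven by deprotonation of the β-keto ester formed.

Step 11
Reactants: 17 methyl (E)-6-iodo-4,4-dimethyl-3-oxohept-5-enoate
Product: 18 methyl (2E,5E)-6-iodo-3-methoxy-4,4-dimethylhepta-2,5-dienoate
Conditions: HC(OMe)3, MeOH, H2SO4 (cat.), 60 °C
Reagents that add atoms: trimethyl orthoformate, COC(OC)OC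
Why: Acid-catalysed ketalisation and loss of methanol (enol ether formation) should give, under equilibrating conditions, the (E)-β-methoxyacrylate with methoxy trans to the ester, the geometry that later lets the carbonyl carbon reach C10.

Step 12
Reactants: 18 methyl (2E,5E)-6-iodo-3-methoxy-4,4-dimethylhepta-2,5-dienoate
Product: 19 (2E,5E)-6-iodo-3-methoxy-4,4-dimethylhepta-2,5-dien-1-ol
Conditions: i-Bu2AlH, CH2Cl2, −78 °C
Reagents that add atoms: none
Why: 1,2-Reduction of the vinylogous carbonate ester with i-Bu2AlH should give the allylic alcohol without touching the alkenyl iodide or the enol ether.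

Step 13
Reactants: 19 (2E,5E)-6-iodo-3-methoxy-4,4-dimethylhepta-2,5-dien-1-ol; 9 (1S,5R)-1-ethenyl-6-methylidenebicyclo[3.2.1]octan-2-one
Product: 21 tertiary carbinol diol (alkenyl chain on C9 of the bicycle), via lithium alkoxide alkenyllithium 20 (not isolated)
Conditions: t-BuLi (3 equiv), Et2O, −78 °C; CeCl3, THF, −78 °C; then 9, −78 to −40 °C
Reagents that add atoms: none
Why: Iodine–lithium exchange with retention of alkene geometry and 1,2-addition of the derived organocerium reagent to the hindered, enolisable ketone should occur anti to the axial C8–C15 bond of the two-carbon bridge (axial attack on the six-membered ring), which sets the C9 carbinol with the alkenyl group where C10 sits in an ent-kaurane.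

Step 14
Reactants: 21 tertiary carbinol diol
Product: 22 tertiary carbinol β-methoxy enal
Conditions: MnO2, CH2Cl2, rt
Reagents that add atoms: none
Why: MnO2 should oxidise only the primary allylic alcohol, giving the non-enolisable vinylogous formate ester while the tertiary carbinol is inert.

Step 15
Reactants: 22 tertiary carbinol β-methoxy enal
Product: 26 3-methoxy-1-(triethylsilyloxy)-8,9-seco-ent-kaura-2,7,16-trien-9-one, via potassium alkoxide 23 (not isolated), via potassium enolate 24 (not isolated), via potassium aldolate 25 (not isolated)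
Conditions: KH, 18-crown-6, THF, 0 °C to rt; then Et3SiCl, −78 °C
Reagents that add atoms: chlorotriethylsilane, CC[Si](Cl)(CC)CC
Why: Deprotonation gives the tertiary potassium alkoxide, whose anionic oxy-Cope rearrangement across the 1,5-diene C5=C10–C9–C8–C7=C6 cleaves the C8–C9 bond of the bicyclo[3.2.1]octane, forms C5–C6 and expands the six-membered ring to the ten-membered ring, after which the regiodefined tetrasubstituted enolate (O–C9=C10) adds to the tethered β-methoxy enal (C10–C1) and the aldolate is silylated. The closest known reaction type is the tandem anionic oxy-Cope rearrangement/intramolecular aldol (enolate-trapping) sequence of 1,2-dialkenylcycloalkanols. The ten-membered ring closes by [3,3]-sigmatropic four-carbon ring expansion and ring A by a 6-(enolexo)-exo-trig aldol addition. C5 is set by the chair transition state, which is the ring B chair of an ent-kaurane (C10 axial on C9 and anti to C15, the (E)-alkene placing C4 pseudo-equatorial); C10 is set because C1 can reach only the enolate face opposite the new C5–C6 bond, which gives the trans ring fusion; C1 is set by the closed, potassium-bridged chair arrangement that places the oxygen equatorial. The step needs the [3,3] shift instead of heterolytic fragmentation, and C-attack at C1 instead of proton transfer or attack at C3; the first is secured by the rigidly gauche alkenyl groups and the strain of the bicycle, the second by the absence of acidic C–H bonds in the aldehyde, the neopentyl shielding of C3 and the (E)-enol ether geometry that holds C1 next to C10.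

Step 16
Reactants: 26 3-methoxy-1-(triethylsilyloxy)-8,9-seco-ent-kaura-2,7,16-trien-9-one
Product: 27 1-(triethylsilyloxy)-8,9-seco-ent-kaura-7,16-diene-3,9-dione
Conditions: oxalic acid (aq.), THF, 0 °C
Reagents that add atoms: water, O
Why: Mild acidic enol ether hydrolysis (C2 protonation, hydration of the oxocarbenium ion) should be faster than cleavage or β-elimination of the hindered silyl ether.

Step 17
Reactants: 27 1-(triethylsilyloxy)-8,9-seco-ent-kaura-7,16-diene-3,9-dione
Product: 28 3-hydroxy-1-(triethylsilyloxy)-8,9-seco-ent-kaura-7,16-dien-9-one (axial 3-alcohol)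
Conditions: LiBH(s-Bu)3, THF, −78 °C
Reagents that add atoms: none
Why: The bulky hydride should reduce the six-membered ketone from the equatorial direction to give the axial (3S) alcohol, while the ten-membered-ring ketone at C9, flanked by quaternary C10, is much less reactive (diastereoselective ketone reduction).

Step 18
Reactants: 28 3-hydroxy-1-(triethylsilyloxy)-8,9-seco-ent-kaura-7,16-dien-9-one
Product: 29 3-acetoxy-1-(triethylsilyloxy)-8,9-seco-ent-kaura-7,16-dien-9-one
Conditions: Ac2O, Et3N, DMAP (cat.), CH2Cl2, rt
Reagents that add atoms: acetic anhydride, CC(=O)OC(C)=O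
Why: DMAP-catalysed acylation of the only free hydroxyl group should give the C3 acetate.

Step 19
Reactants: 29 3-acetoxy-1-(triethylsilyloxy)-8,9-seco-ent-kaura-7,16-dien-9-one
Product: 30 3-acetoxy-1-hydroxy-8,9-seco-ent-kaura-7,16-dien-9-one
Conditions: HF·pyridine, pyridine/THF, 0 °C
Reagents that add atoms: none
Why: Buffered fluoride-mediated desilylation should free the C1 hydroxyl while keeping the acetate and the β-hydroxy ketone intact.

Step 20
Reactants: 30 3-acetoxy-1-hydroxy-8,9-seco-ent-kaura-7,16-dien-9-one
Product: 31 3-acetoxy-1,15-dihydroxy-8,9-seco-ent-kaura-7,16-dien-9-one (C15 configuration not assigned)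
Conditions: SeO2 (cat.), t-BuOOH, CH2Cl2, 0 °C to rt
Reagents that add atoms: tert-butyl hydroperoxide, CC(C)(C)OO
Why: SeO2 allylic oxidation (ene reaction, then [2,3]-sigmatropic shift) should attack C15, the methylene allylic to both the exocyclic C16 methylene and the C7=C8 bond and sitting at the (E)-position of the more substituted alkene terminus; the new carbinol configuration is of no consequence.

Step 21
Reactants: 31 3-acetoxy-1,15-dihydroxy-8,9-seco-ent-kaura-7,16-dien-9-one
Product: 32 3-acetoxy-1-hydroxy-8,9-seco-ent-kaura-7,16-diene-9,15-dione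
Conditions: MnO2, CH2Cl2, rt
Reagents that add atoms: none
Why: MnO2 should oxidise the doubly allylic alcohol to the cross-conjugated dienone and leave the saturated secondary alcohol at C1 untouched (chemoselective allylic alcohol oxidation).

Step 22
Reactants: 32 3-acetoxy-1-hydroxy-8,9-seco-ent-kaura-7,16-diene-9,15-dione
Product: 34 target CNP0223751.1, via allylic hydroperoxide 33 (not isolated)
Conditions: O2, hν (visible), tetraphenylporphyrin (cat.), CH2Cl2, −20 °C; then Me2S
Reagents that add atoms: dioxygen, O=O
Why: The Schenck ene reaction of singlet oxygen with the s-cis enone should follow the geminal rule for α,β-unsaturated carbonyls (hydrogen taken from C14 on the α-carbon, oxygen to the β-carbon C7, double bond to C8=C14), the trisubstituted alkene reacting before the 1,1-disubstituted methylene, and oxygen should arrive on the outer face of C7=C8 opposite the transannular C9 carbonyl to give (7R) before reduction of the hydroperoxide.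

**Compound list**
1 | (+)-nopinone, (1R,5S)-6,6-dimethylbicyclo[3.1.1]heptan-2-one | O=C1CC[C@H]2C[C@@H]1C2(C)C | starting material
2 | lithium aldolate of nopinone and acetaldehyde (3-(1-oxidoethyl) derivative, diastereomer mixture at the two new centres) | [Li+].CC([O-])C1C[C@H]2C[C@@H](C1=O)C2(C)C | intermediate
3 | 3-[1-(methylsulfonyloxy)ethyl]nopinone (diastereomer mixture) | CC(OS(C)(=O)=O)C1C[C@H]2C[C@@H](C1=O)C2(C)C | intermediate
4 | (E)-3-ethylidenenopinone, (1R,5R,E)-3-ethylidene-6,6-dimethylbicyclo[3.1.1]heptan-2-one | C/C=C1/C(=O)[C@@H]2C[C@H](C1)C2(C)C | intermediate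
5 | (R,E)-4-(2-bromopropan-2-yl)-2-ethylidenecyclohexan-1-one | C/C=C1/C(=O)CC[C@H](C1)C(C)(C)Br | intermediate
6 | (R,E)-2-ethylidene-4-(prop-1-en-2-yl)cyclohexan-1-one | C/C=C1/C(=O)CC[C@H](C1)C(C)=C | intermediate
7 | (R,E)-4-(3-chloroprop-1-en-2-yl)-2-ethylidenecyclohexan-1-one | C/C=C1/C(=O)CC[C@H](C1)C(CCl)=C | intermediate
8 | potassium dienolate of 7 (1-oxido-2-vinylcyclohexene form) | [K+].C=CC1=C([O-])CC[C@H](C1)C(CCl)=C | intermediate
9 | (1S,5R)-1-ethenyl-6-methylidenebicyclo[3.2.1]octan-2-one (C8 and C13 as in an ent-kaurane) | C=C[C@@]12CC(=C)[C@@H](C1)CCC2=O | intermediate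
10 | methyl 3-hydroxy-2,2-dimethylpropanoate | COC(=O)C(C)(C)CO | starting material
11 | methyl 2,2-dimethyl-3-oxopropanoate | COC(=O)C(C)(C)C=O | intermediate
12 | methyl 2,2-dimethylbut-3-ynoate | COC(=O)C(C)(C)C#C | intermediate
13 | lithium acetylide of 12 | [Li+].COC(=O)C(C)(C)C#[C-] | intermediate
14 | methyl 2,2-dimethylpent-3-ynoate | COC(=O)C(C)(C)C#CC | intermediate
15 | (E)-alkenylzirconocene chloride from 14 (Zr on the methyl-bearing carbon, trans to the quaternary carbon) | COC(=O)C(C)(C)/C=C(C)/[Zr](Cl)(C1C=CC=C1)C1C=CC=C1 | intermediate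
16 | methyl (E)-4-iodo-2,2-dimethylpent-3-enoate | COC(=O)C(C)(C)/C=C(/I)C | intermediate
17 | methyl (E)-6-iodo-4,4-dimethyl-3-oxohept-5-enoate | COC(=O)CC(=O)C(C)(C)/C=C(/I)C | intermediate
18 | methyl (2E,5E)-6-iodo-3-methoxy-4,4-dimethylhepta-2,5-dienoate | COC(=O)/C=C(/OC)C(C)(C)/C=C(/I)C | intermediate
19 | (2E,5E)-6-iodo-3-methoxy-4,4-dimethylhepta-2,5-dien-1-ol | OC/C=C(/OC)C(C)(C)/C=C(/I)C | intermediate
20 | lithium alkoxide/alkenyllithium from 19 (iodine replaced by lithium with retention) | [Li+].[O-]C/C=C(/OC)C(C)(C)/C=C(/[Li])C | intermediate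
21 | (1S,5R)-1-ethenyl-6-methylidenebicyclo[3.2.1]octan-2-ol bearing at C2 (kaurane C9), anti to the two-carbon bridge, the (2E,5E)-7-hydroxy-5-methoxy-4,4-dimethylhepta-2,5-dien-2-yl group | C=C[C@@]12CC(=C)[C@@H](C1)CC[C@@]2(O)/C(C)=C/C(C)(C)/C(OC)=C\CO | intermediate
22 | the same carbinol with the (2E,5E)-5-methoxy-4,4-dimethyl-7-oxohepta-2,5-dien-2-yl group (β-methoxy enal) | C=C[C@@]12CC(=C)[C@@H](C1)CC[C@@]2(O)/C(C)=C/C(C)(C)/C(OC)=C\C=O | intermediate
23 | potassium alkoxide of 22 | [K+].C=C[C@@]12CC(=C)[C@@H](C1)CC[C@@]2([O-])/C(C)=C/C(C)(C)/C(OC)=C\C=O | intermediate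
24 | potassium enolate after ring expansion (ten-membered ring, C9–O/C10 enolate with C5 and C11 trans, (7E)-alkene, ring A open, 5S) | [K+].C=C1C/C2=C/C[C@H](C(C)(C)/C(OC)=C\C=O)/C(C)=C(\[O-])CC[C@@H]1C2 | intermediate
25 | potassium aldolate (ring A closed, C1 alkoxide) | [K+].C=C1C/C2=C/C[C@H]3[C@](C)(C(=O)CC[C@@H]1C2)[C@@H]([O-])C=C(OC)C3(C)C | intermediate
26 | (7E)-3-methoxy-1-(triethylsilyloxy)-8,9-seco-ent-kaura-2,7,16-trien-9-one (C1, C5, C10, C13 as in the target) | C=C1C/C2=C/C[C@H]3[C@](C)(C(=O)CC[C@@H]1C2)[C@@H](O[Si](CC)(CC)CC)C=C(OC)C3(C)C | intermediate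
27 | (7E)-1-(triethylsilyloxy)-8,9-seco-ent-kaura-7,16-diene-3,9-dione | C=C1C/C2=C/C[C@H]3[C@](C)(C(=O)CC[C@@H]1C2)[C@@H](O[Si](CC)(CC)CC)CC(=O)C3(C)C | intermediate
28 | (7E)-3-hydroxy-1-(triethylsilyloxy)-8,9-seco-ent-kaura-7,16-dien-9-one (3S, axial alcohol) | C=C1C/C2=C/C[C@H]3[C@](C)(C(=O)CC[C@@H]1C2)[C@@H](O[Si](CC)(CC)CC)C[C@H](O)C3(C)C | intermediate
29 | (7E)-3-acetoxy-1-(triethylsilyloxy)-8,9-seco-ent-kaura-7,16-dien-9-one | C=C1C/C2=C/C[C@H]3[C@](C)(C(=O)CC[C@@H]1C2)[C@@H](O[Si](CC)(CC)CC)C[C@H](OC(C)=O)C3(C)C | intermediate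
30 | (7E)-3-acetoxy-1-hydroxy-8,9-seco-ent-kaura-7,16-dien-9-one | C=C1C/C2=C/C[C@H]3[C@](C)(C(=O)CC[C@@H]1C2)[C@@H](O)C[C@H](OC(C)=O)C3(C)C | intermediate
31 | (7E)-3-acetoxy-1,15-dihydroxy-8,9-seco-ent-kaura-7,16-dien-9-one (C15 not assigned) | C=C1C(O)/C2=C/C[C@H]3[C@](C)(C(=O)CC[C@@H]1C2)[C@@H](O)C[C@H](OC(C)=O)C3(C)C | intermediate
32 | (7E)-3-acetoxy-1-hydroxy-8,9-seco-ent-kaura-7,16-diene-9,15-dione | C=C1C(=O)/C2=C/C[C@H]3[C@](C)(C(=O)CC[C@@H]1C2)[C@@H](O)C[C@H](OC(C)=O)C3(C)C | intermediate
33 | 7-hydroperoxide of the target (3-acetoxy-7-hydroperoxy-1-hydroxy-8,9-seco-ent-kaura-8(14),16-diene-9,15-dione) | C=C1C(=O)C2=C[C@H]1CCC(=O)[C@@]1(C)[C@H](C[C@H]2OO)C(C)(C)[C@@H](OC(C)=O)C[C@@H]1O | intermediate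
34 | CNP0223751.1, (1S,3S,5R,7R,10S,13R)-3-acetoxy-1,7-dihydroxy-8,9-seco-ent-kaura-8(14),16-diene-9,15-dione | C=C1C(=O)C2=C[C@H]1CCC(=O)[C@@]1(C)[C@H](C[C@H]2O)C(C)(C)[C@@H](OC(C)=O)C[C@@H]1O | target

**Step count and risks**
Total: 22 steps. Longest linear sequence: 17 steps (steps 6–12, then 13–22, from methyl 3-hydroxy-2,2-dimethylpropanoate).

The three steps most likely to fail:

Step 15. After the [3,3] shift the aldol ring closure may be slow or reversible, because the tetrasubstituted enolate is hindered and the vinylogous-ester carbonyl is deactivated. Protonation or O-silylation of the enolate would then leave ring A open. Fallback: from 22 the anionic oxy-Cope rearrangement is run alone (KH, 18-crown-6, THF) and the enolate is trapped on oxygen with Et3SiCl to give the triethylsilyl enol ether F1. F1 is then cyclised under fluoride catalysis (Bu4N[Ph3SiF2], THF, 0 °C) in a silyl-transfer Mukaiyama aldol addition, in which the aldolate is captured irreversibly as its silyl ether. This returns to the route at 26.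

Step 22. Oxygen transfer may show poor site selectivity (reaction at the exocyclic methylene enone) or poor facial selectivity at C7, and the product may be over-oxidised. Fallback: from 32, epoxidation of the trisubstituted enone double bond with dimethyldioxirane (acetone, 0 °C) should give the 7,8-epoxy ketone F2. Reductive opening of the α,β-epoxy ketone at C8 with SmI2 (THF/MeOH, −90 °C) should give the β-hydroxy ketone F3. α-Selenenylation at C8 (PhSeCl, EtOAc) should give the selenide F4, and oxidation with H2O2 should give a selenoxide that eliminates syn toward C14, away from the carbinol carbon. This returns to the route at 34.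

Step 5. Regiocontrol of enolate formation may be lost (alkylation through the cross-conjugated C11 enolate) or O-alkylation may compete. Fallback: from 7, thermodynamic enol acetylation (isopropenyl acetate, TsOH cat.) should give the linear dienol acetate F5. Cleavage with MeLi (2 equiv, 1,2-dimethoxyethane, 0 °C) generates the lithium dienolate regiospecifically under aprotic, non-equilibrating conditions, and intramolecular α-alkylation then returns to the route at 9.

Further compounds
F1 | step 15 | triethylsilyl enol ether of the ring-expanded ketone (ten-membered ring, ring A open, β-methoxy enal side chain) | C=C1C/C2=C/C[C@H](C(C)(C)/C(OC)=C\C=O)/C(C)=C(\O[Si](CC)(CC)CC)CC[C@@H]1C2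
F2 | step 22 | 3-acetoxy-7,8-epoxy-1-hydroxy-8,9-seco-ent-kaur-16-ene-9,15-dione (epoxide oxygen on the outer face) | C=C1C(=O)[C@]24O[C@@H]4C[C@H]3[C@](C)(C(=O)CC[C@@H]1C2)[C@@H](O)C[C@H](OC(C)=O)C3(C)C
F3 | step 22 | 3-acetoxy-1,7-dihydroxy-8,9-seco-ent-kaur-16-ene-9,15-dione (7R, C8 epimers) | C=C1C(=O)C2[C@H](O)C[C@H]3[C@](C)(C(=O)CC[C@@H]1C2)[C@@H](O)C[C@H](OC(C)=O)C3(C)C
F4 | step 22 | 8-(phenylselanyl) derivative of F3 (C8 not assigned) | C=C1C(=O)C2([Se]c4ccccc4)[C@H](O)C[C@H]3[C@](C)(C(=O)CC[C@@H]1C2)[C@@H](O)C[C@H](OC(C)=O)C3(C)C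
F5 | step 5 | (R)-4-(3-chloroprop-1-en-2-yl)-2-ethenylcyclohex-1-en-1-yl acetate | C=CC1=C(OC(C)=O)CC[C@H](C1)C(CCl)=C
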